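Numbering follows the germacrane skeleton: C1 ketone, C4/C5 oxirane, C6 lactone O–CH, C7=C11, C8 ester carbinol, C9 CH2, C10 CH–CH3, C12 lactone C=O, C13 CH2OAc.
Enabling feature: inside the ten-membered carbocycle, the C1 ketone, the methyl-bearing C10, the C9 methylene and the oxygenated C8 form a γ-oxy ketone (homoaldol) array. A cis-1-alkyl-2-methylcyclopropanol built from C1, C9 and C10 stores C9 as a latent nucleophile, with C10 already configured.
Cuts: O8–methacryloyl; C8–C9 (opens the ten-membered ring, with C1–C9 restored as the temporary cyclopropane bond); C8=O back to a vinyl group; C7–C8, C11–C13 and O6–C12 (butenolide); C6–C7; the cyclopropane back to a C1 ester; then the ester and oxirane back to the two alkenes of nerol.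
Forward: oxirane first, cyclopropane second, butenolide third, and the ten-membered ring last, closing as the cyclopropane is spent. The chain grows linearly from nerol by a propyl Grignard, a propiolate, a vinyl and a formaldehyde unit.
Stereochemistry: C4/C5 come from Sharpless epoxidation, C10 (and the transient C1) from a TADDOLate-controlled Kulinkovich reaction, C6 from Felkin–Anh addition to the epoxy aldehyde, and C8 from the folded macrocyclisation transition state.
Key step: step 12

Assumption: the (4R,5R)-TADDOLate is taken to deliver the (1S,2S)-cyclopropanol; if the sense of induction is the reverse, the equally available (4S,5S)-ligand is used and nothing else changes.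

Step 1
Reactants: 1 nerol, (Z)-3,7-dimethylocta-2,6-dien-1-ol
Product: 2 (2R,3S)-2,3-epoxynerol, [(2R,3S)-3-methyl-3-(4-methylpent-3-en-1-yl)oxiran-2-yl]methanol
Conditions: Ti(OiPr)4 (10 mol %), D-(−)-diethyl tartrate (12 mol %), t-BuOOH, 4 Å MS, CH2Cl2, −20 °C
Reagents that add atoms: tert-butyl hydroperoxide, CC(C)(C)OO
Why: Sharpless asymmetric epoxidation touches only the allylic alkene, is stereospecific for the Z geometry (C3 and C6 stay cis on the oxirane) and, with the D-(−)-tartrate, delivers oxygen to the face that gives 4S,5R.

Step 2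
Reactants: 2 (2R,3S)-2,3-epoxynerol
Product: 3 triethyl{[(2R,3S)-3-methyl-3-(4-methylpent-3-en-1-yl)oxiran-2-yl]methoxy}silane
Conditions: Et3SiCl, imidazole, CH2Cl2, 0 °C
Reagents that add atoms: chlorotriethylsilane, CC[Si](Cl)(CC)CC
Why: Standard silylation of a primary alcohol under mild base avoids Payne rearrangement and installs a group that can later be oxidised off directly.

Step 3
Reactants: 3 triethylsilyl ether of epoxynerol
Product: 4 methyl 3-[(2S,3R)-2-methyl-3-(triethylsilyloxymethyl)oxiran-2-yl]propanoate
Conditions: O3, NaOH (2.5 M in MeOH), CH2Cl2, −78 °C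
Reagents that add atoms: ozone, [O-][O+]=O; methanol, CO
Why: Ozonolysis in methanolic base turns the CH= end of the only remaining alkene straight into the C1 methyl ester, and at −78 °C the oxirane and silyl ether should survive the short contact with base.

Step 4
Reactants: 4 methyl ester; 5 propylmagnesium bromide
Product: 6 (1S,2S)-2-methyl-1-{2-[(2S,3R)-2-methyl-3-(triethylsilyloxymethyl)oxiran-2-yl]ethyl}cyclopropan-1-ol
Conditions: Ti(OiPr)2[(4R,5R)-TADDOLate] (1.0 equiv), 5 (2.5 equiv, added over 2 h), THF, 0 → 20 °C; H2O
Reagents that add atoms: none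
Why: In this enantioselective Kulinkovich cyclopropanation, the 2-methyltitanacyclopropane formed from 5 on the C2-symmetric Ti(TADDOLate) fragment acts as a 1,2-dicarbanion toward the ester, the usual cis preference puts the C2 chain and the C10 methyl on the same ring face, the ligand should select 1S,10S, and slow Grignard addition keeps the hindered trisubstituted oxirane out of reach.

Step 5
Reactants: 6 cyclopropanol
Product: 7 bis(triethylsilyl) ether, triethyl{[(2R,3S)-3-methyl-3-{2-[(1S,2S)-2-methyl-1-(triethylsilyloxy)cyclopropyl]ethyl}oxiran-2-yl]methoxy}silane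
Conditions: Et3SiCl, imidazole, DMAP (cat.), DMF, 23 °C
Reagents that add atoms: chlorotriethylsilane, CC[Si](Cl)(CC)CC
Why: Silylation of the unhindered, fairly acidic cyclopropanol oxygen masks the latent homoenolate against the bases and copper reagents to come, without a Lewis acid that could open the oxirane.

Step 6
Reactants: 7 bis(triethylsilyl) ether
Product: 8 (2S,3S)-3-methyl-3-{2-[(1S,2S)-2-methyl-1-(triethylsilyloxy)cyclopropyl]ethyl}oxirane-2-carbaldehyde
Conditions: (COCl)2, DMSO, CH2Cl2, −78 → −40 °C; Et3N, −78 → 0 °C
Reagents that add atoms: none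
Why: Under Swern conditions a primary triethylsilyl ether is displaced by the chlorosulfonium salt and oxidised directly to the aldehyde while a tertiary silyl ether stays, and C5 keeps its geometry (the descriptor changes only through CIP priorities).

Step 7
Reactants: 8 epoxy aldehyde; 9 methyl propiolate
Product: 11 methyl (4R)-4-hydroxy-4-[(2R,3S)-3-methyl-3-{2-[(1S,2S)-2-methyl-1-(triethylsilyloxy)cyclopropyl]ethyl}oxiran-2-yl]but-2-ynoate, via lithium methyl propiolate 10 (not isolated)
Conditions: 9, LiN(SiMe3)2, THF, −78 °C; then 8, −78 °C; AcOH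
Reagents that add atoms: none
Why: 1,2-Addition of a lithium acetylide to an α,β-epoxy aldehyde in THF follows the Felkin–Anh model (attack anti to the C5–O bond and past H5 rather than past C4 with its cis C3 chain), which should set 6R and forms C6–C7.

Step 8
Reactants: 11 γ-hydroxy alkynoate; 12 vinylmagnesium bromide
Product: 15 (5R)-3-(hydroxymethyl)-4-vinyl-5-[(2R,3S)-3-methyl-3-{2-[(1S,2S)-2-methyl-1-(triethylsilyloxy)cyclopropyl]ethyl}oxiran-2-yl]furan-2(5H)-one, via alkenylcopper adduct 13 (not isolated), via open-chain hydroxy ester 14 (not isolated)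
Conditions: 12 (6 equiv), CuI (2.5 equiv), THF, −78 → −40 °C; 11, −78 °C; monomeric CH2O in THF, −78 → −40 °C; H2O; SiO2
Reagents that add atoms: formaldehyde, C=O
Why: Syn-carbocupration of the alkynoate puts the vinyl group on C7 and copper on C11 on the same side, the configurationally stable alkenylcopper 13 is captured at C11 by formaldehyde (tandem conjugate addition–aldol of an alkynoate), and because O6 and C12 are then cis the (Z)-hydroxy ester 14 lactonises without touching C6.

Step 9
Reactants: 15 hydroxymethyl butenolide
Product: 16 {(5R)-2-oxo-4-vinyl-5-[(2R,3S)-3-methyl-3-{2-[(1S,2S)-2-methyl-1-(triethylsilyloxy)cyclopropyl]ethyl}oxiran-2-yl]-2,5-dihydrofuran-3-yl}methyl acetate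
Conditions: Ac2O, pyridine, DMAP (cat.), CH2Cl2, 0 °C
Reagents that add atoms: acetic anhydride, CC(=O)OC(C)=O
Why: DMAP-catalysed acetylation of the only free, primary alcohol installs the C13 acetate of the target under conditions too mild to deprotonate C6.

Step 10
Reactants: 16 vinyl butenolide acetate
Product: 17 {(5R)-4-formyl-2-oxo-5-[(2R,3S)-3-methyl-3-{2-[(1S,2S)-2-methyl-1-(triethylsilyloxy)cyclopropyl]ethyl}oxiran-2-yl]-2,5-dihydrofuran-3-yl}methyl acetate
Conditions: OsO4 (2 mol %), NaIO4, 2,6-lutidine, dioxane/H2O, 0 → 23 °C
Reagents that add atoms: osmium tetroxide, O=[Os](=O)(=O)=O; sodium periodate, [Na+].[O-]I(=O)(=O)=O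
Why: In this Lemieux–Johnson cleavage OsO4 selects the monosubstituted terminal alkene over the tetrasubstituted, acceptor-bound C7=C11, periodate cleaves the diol to the C8 aldehyde, and lutidine buffers the medium for the oxirane and silyl ether.

Step 11
Reactants: 17 silyl-protected formyl butenolide
Product: 18 {(5R)-4-formyl-5-[(2R,3S)-3-{2-[(1S,2S)-1-hydroxy-2-methylcyclopropyl]ethyl}-3-methyloxiran-2-yl]-2-oxo-2,5-dihydrofuran-3-yl}methyl acetate
Conditions: HF·pyridine, pyridine, THF, 0 °C
Reagents that add atoms: none
Why: Pyridine-buffered HF desilylation is known to spare trisubstituted oxiranes, acetates and aldehydes, and it avoids basic fluoride, which would attack H6 or open the freed cyclopropanol; 18 is used at once.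

Step 12
Reactants: 18 formyl butenolide cyclopropanol
Product: 22 (4S,5R,6R,8R,10S)-13-acetoxy-4,5-epoxy-8-hydroxy-1-oxogermacr-7(11)-en-12,6-olide, via ethylzinc cyclopropoxide 19 (not isolated), via zinc homoenolate 20 (not isolated), via zinc alkoxide 21 (not isolated)
Conditions: Et2Zn (1.0 equiv), THF (1 mM), −30 → 40 °C; pH 7 phosphate buffer, 0 °C
Reagents that add atoms: none
Why: Proposed new method: Et2Zn deprotonates the cyclopropanol to 19, strain release breaks the less substituted C1–C9 bond to give the ketone-chelated primary alkylzinc 20, and its C9–Zn bond adds to the formyl carbon C8 to give alkoxide 21, which the buffer protonates to 22. The closest known reaction types are the generation of zinc homoenolates from cyclopropanols with Et2Zn and their capture by enones, allylic halides or acyl chlorides, together with the Lewis-acid-assisted addition of zinc or titanium ester homoenolates to aldehydes; an intramolecular 1,2-addition of a ketone homoenolate that closes a medium ring has not been shown. The ten-membered carbocycle closes in the 10-exo-trig mode (the C8=O bond stays outside the new ring), helped by high dilution and by the cis-oxirane and the flat butenolide, which fix several ring torsions and bring C9 close to C8. C8 is the only new stereocentre: allylic 1,3-strain with C13H2OAc should hold the formyl group s-trans (C8–H toward C13, oxygen toward C6), the cis-oxirane lies over the Si face and turns C3 back to the level of the butenolide plane, so C2–C1–C10–C9 has to pass underneath and C9 should meet the Re face, giving 8R. Regioselective opening is secured by the C10 methyl group (zinc ends on the primary carbon, so C10 is untouched and stays S), and chemoselectivity rests on the low polarity of the C–Zn bond, toward which the oxirane, acetate, lactone and freed C1 ketone are inert at this temperature, whereas the formyl group, made electron-poor by the ene-lactone, is not. One equivalent of Et2Zn, no amine and at most 40 °C are chosen so that no second zinc base remains to enolise C1/C10, to remove H6 next to the oxirane or to favour ethyl transfer.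

Step 13
Reactants: 22 8-hydroxy germacranolide
Product: 23 target, (4S,5R,6R,8R,10S)-13-acetoxy-4,5-epoxy-8-methacryloyloxy-1-oxogermacr-7(11)-en-12,6-olide
Conditions: methacrylic anhydride, DMAP (cat.), Et3N, CH2Cl2, 0 °C
Reagents that add atoms: methacrylic anhydride, C=C(C)C(=O)OC(=O)C(C)=C
Why: DMAP-catalysed acylation proceeds with retention at C8, O8 lies trans to C12 across C7=C11 so the lactone cannot migrate, and prompt acylation at 0 °C forestalls an acetyl shift from O13 and drains any transannular C1 hemiketal through the open hydroxy ketone.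

Compound list
1 | nerol | CC(C)=CCC/C(C)=C\CO | starting material
2 | (2R,3S)-2,3-epoxynerol | OC[C@H]1O[C@@]1(C)CCC=C(C)C | intermediate
3 | triethylsilyl ether of 2 | CC[Si](CC)(CC)OC[C@H]1O[C@@]1(C)CCC=C(C)C | intermediate
4 | methyl 3-[(2S,3R)-2-methyl-3-(triethylsilyloxymethyl)oxiran-2-yl]propanoate | CC[Si](CC)(CC)OC[C@H]1O[C@@]1(C)CCC(=O)OC | intermediate
5 | propylmagnesium bromide | CCC[Mg]Br | starting material
6 | (1S,2S)-cyclopropanol with primary silyl ether | CC[Si](CC)(CC)OC[C@H]1O[C@@]1(C)CC[C@]2(O)C[C@@H]2C | intermediate
7 | bis(triethylsilyl) ether | CC[Si](CC)(CC)OC[C@H]1O[C@@]1(C)CC[C@]2(O[Si](CC)(CC)CC)C[C@@H]2C | intermediate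
8 | (2S,3S)-epoxy aldehyde | O=C[C@H]1O[C@@]1(C)CC[C@]2(O[Si](CC)(CC)CC)C[C@@H]2C | intermediate
9 | methyl propiolate | C#CC(=O)OC | starting material
10 | lithium methyl propiolate | [Li]C#CC(=O)OC | intermediate
11 | (4R)-γ-hydroxy alkynoate | COC(=O)C#C[C@@H](O)[C@H]1O[C@@]1(C)CC[C@]2(O[Si](CC)(CC)CC)C[C@@H]2C | intermediate
12 | vinylmagnesium bromide | C=C[Mg]Br | starting material
13 | alkenylcopper adduct (vinyl on C7, copper on C11, C6 bromomagnesium alkoxide) | COC(=O)/C([Cu])=C(C=C)\[C@@H](O[Mg]Br)[C@H]1O[C@@]1(C)CC[C@]2(O[Si](CC)(CC)CC)C[C@@H]2C | intermediate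
14 | (Z)-open-chain hydroxy ester | COC(=O)/C(CO)=C(C=C)\[C@@H](O)[C@H]1O[C@@]1(C)CC[C@]2(O[Si](CC)(CC)CC)C[C@@H]2C | intermediate
15 | (5R)-3-hydroxymethyl-4-vinyl butenolide | C=CC1=C(CO)C(=O)O[C@H]1[C@H]2O[C@@]2(C)CC[C@]3(O[Si](CC)(CC)CC)C[C@@H]3C | intermediate
16 | (5R)-3-acetoxymethyl-4-vinyl butenolide | C=CC1=C(COC(C)=O)C(=O)O[C@H]1[C@H]2O[C@@]2(C)CC[C@]3(O[Si](CC)(CC)CC)C[C@@H]3C | intermediate
17 | (5R)-3-acetoxymethyl-4-formyl butenolide, silyl-protected | O=CC1=C(COC(C)=O)C(=O)O[C@H]1[C@H]2O[C@@]2(C)CC[C@]3(O[Si](CC)(CC)CC)C[C@@H]3C | intermediate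
18 | (5R)-3-acetoxymethyl-4-formyl butenolide with free (1S,2S)-cyclopropanol | O=CC1=C(COC(C)=O)C(=O)O[C@H]1[C@H]2O[C@@]2(C)CC[C@]3(O)C[C@@H]3C | intermediate
19 | ethylzinc cyclopropoxide | O=CC1=C(COC(C)=O)C(=O)O[C@H]1[C@H]2O[C@@]2(C)CC[C@]3(O[Zn]CC)C[C@@H]3C | intermediate
20 | zinc homoenolate (C9–ZnEt, C1 ketone) | O=CC1=C(COC(C)=O)C(=O)O[C@H]1[C@H]2O[C@@]2(C)CCC(=O)[C@@H](C)C[Zn]CC | intermediate
21 | zinc alkoxide of 22 | CC[Zn]O[C@@H]1C[C@H](C)C(=O)CC[C@]2(C)O[C@@H]2[C@@H]2OC(=O)C(COC(C)=O)=C21 | intermediate
22 | 8-hydroxy germacranolide | O[C@@H]1C[C@H](C)C(=O)CC[C@]2(C)O[C@@H]2[C@@H]2OC(=O)C(COC(C)=O)=C21 | intermediate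
23 | CNP0128625.1 | C=C(C)C(=O)O[C@@H]1C[C@H](C)C(=O)CC[C@]2(C)O[C@@H]2[C@@H]2OC(=O)C(COC(C)=O)=C21 | target

Total steps: 13. Longest linear sequence: 13 steps, from nerol to 23.

Steps most likely to fail

Step 12.
- **What may go wrong:** The cyclopropoxide/homoenolate equilibrium may supply too little C9–zinc species for a slow medium-ring closure. Other processes could then take over: proton transfer to C9, ethyl transfer to the aldehyde, removal of H6 followed by β-opening of the oxirane, or intermolecular addition. The two faces of C8 may also be poorly differentiated.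
- **Fallback (known chemistry, no basic alkoxide):** It sets out from 18. N-Iodosuccinimide in CH2Cl2 at 0 °C in the dark opens the cyclopropanol by electrophilic attack at the unsubstituted C9 (halogenative ring opening of cyclopropanols). This gives the β-iodo ketone F1 with C10 untouched. F1 is then added slowly to CrCl2 and catalytic cobalt phthalocyanine, Co(C32H16N8), in THF/DMF. This is the cobalt-catalysed Nozaki–Hiyama-type formation of an alkylchromium reagent, which selects aldehydes over ketones and esters under non-basic conditions. It forms the same C8–C9 bond and comes back to the route at 22.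

Step 4.
- **What may go wrong:** Enantioface discrimination by the TADDOLate may be weak, which would erode C10. The Grignard reagent or low-valent titanium may also attack the oxirane.
- **Fallback:** It sets out from 4 and 5. The ordinary Kulinkovich reaction with catalytic Ti(OiPr)4 gives both cis-cyclopropanols, namely 6 and the (1R,2R)-cyclopropanol diastereomer F2. Esterification of the mixture with (S)-O-methylmandelic acid (DCC, DMAP, CH2Cl2) gives the mandelate of the (1S,2S)-isomer F3 and the mandelate of the (1R,2R)-isomer F4. Their extra stereocentre next to the ring should allow separation by chromatography or crystallisation. iBu2AlH at −78 °C then releases the cyclopropanol from F3, and the route is rejoined at 6. Stereocontrol thus comes from separation of covalent diastereomers instead of from induction.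

Step 8.
- **What may go wrong:** The alkene geometry may be lost through the allenolate before trapping. Capture of formaldehyde may be sluggish, so that C11 is simply protonated. The cuprate may also attack the oxirane.
- **Fallback:** It sets out from 11 and 12. The same cuprate addition is quenched at −78 °C with I2, a fast and well-known trap for alkenylcopper adducts of alkynoates. After lactonisation this gives the 3-iodo-4-vinylbutenolide F5. Stille coupling of F5 with (tributylstannyl)methanol (Pd(PPh3)4, dioxane, 80 °C) installs C13 as CH2OH and rejoins the route at 15.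

Further compounds
F1 | step 12 | {(5R)-4-formyl-5-[(2R,3S)-3-((4R)-5-iodo-4-methyl-3-oxopentyl)-3-methyloxiran-2-yl]-2-oxo-2,5-dihydrofuran-3-yl}methyl acetate (same spatial arrangement at C10 as in 22) | O=CC1=C(COC(C)=O)C(=O)O[C@H]1[C@H]2O[C@@]2(C)CCC(=O)[C@@H](C)CI
F2 | step 4 | (1R,2R)-2-methyl-1-{2-[(2S,3R)-2-methyl-3-(triethylsilyloxymethyl)oxiran-2-yl]ethyl}cyclopropan-1-ol | CC[Si](CC)(CC)OC[C@H]1O[C@@]1(C)CC[C@@]2(O)C[C@H]2C
F3 | step 4 | (S)-O-methylmandelate of 6 | CC[Si](CC)(CC)OC[C@H]1O[C@@]1(C)CC[C@]2(OC(=O)[C@@H](OC)c3ccccc3)C[C@@H]2C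
F4 | step 4 | (S)-O-methylmandelate of F2 | CC[Si](CC)(CC)OC[C@H]1O[C@@]1(C)CC[C@@]2(OC(=O)[C@@H](OC)c3ccccc3)C[C@H]2C
F5 | step 8 | (5R)-3-iodo-4-vinyl-5-[(2R,3S)-3-methyl-3-{2-[(1S,2S)-2-methyl-1-(triethylsilyloxy)cyclopropyl]ethyl}oxiran-2-yl]furan-2(5H)-one | C=CC1=C(I)C(=O)O[C@H]1[C@H]2O[C@@]2(C)CC[C@]3(O[Si](CC)(CC)CC)C[C@@H]3C
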